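If the reagent is cut from the north-east charge to that of this flask, the product depends on how much catalyst survives the slowing turnover.

| setting | north-east | flask |
|---|---|---|
| starting material | 0.40 M | 0.40 M |
| reagent | 0.66 M | 0.440 M |
| free catalyst | 20 mM | 20 mM |
| remark | run made earlier |  |
| time |  | 15 d |

north-east run (percent of the starting material charged)

| time / h | product / % | starting material / % |
|---|---|---|
| 5.00 | 37.9 | 60.5 |
| 12.0 | 70.9 | 26.9 |
| 25.0 | 91.9 | 5.2 |
| 40.0 | 96.9 | 0.1 |

(readings scatter by 0.5 percentage points)

- percent here means starting material units held: one spent catalyst counts as two
- steps that have been proposed: catalyst intermediate A + product -> spent catalyst; starting material + free catalyst <-> catalyst intermediate A; catalyst intermediate B -> by-product + catalyst intermediate C; reagent + catalyst intermediate A -> catalyst intermediate B; catalyst intermediate C -> free catalyst + product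
- the reaction counts as stopped when no species that holds the starting material changes by six tenths of a point or more over the second half of the time

* why nothing more happens at 15 d, or that something still does (forward and back rates have come level / the reagent has run out first / all of the starting material has reacted / no working catalyst is left / it is still moving)
* product at 15 d, in percent of the starting material charged

In the north-east run, starting material first falls at 0.101 h⁻¹. Its last reading lacks enough balance for 6.00 mM of spent catalyst, since each counts as two. Catalyst intermediate A meets either product, which kills it, or reagent, which turns it over, so the loss per turnover is κ·c(product)/c(reagent). Integrating this over that run, with 0.388 M of product, gives the selectivity factor κ = 0.0305.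

For this flask, I charge the rate in full to reagent, so it starts at 0.0670 h⁻¹. Suppose 13.3 mM ends up spent. Product is then 0.373 M, and κ returns 14.0 mM, close enough. Near the end, reagent slows the rate by a factor 0.152 and lost catalyst by 0.333. Both factors together give a time constant of 296 h, and 15 d holds only 1.22 of those, too few for me to call the starting material consumed. But the north-east readings do not show the rate following a falling reagent: between 12.0 h and 25.0 h starting material falls at 0.126 h⁻¹, faster than the 0.101 h⁻¹ of the first hours. So I keep the reagent's effect on the starting rate, add no further reagent slowing, and count the lost catalyst, which gives a late time constant of 44.8 h, shorter than 15 d, with 8.04 of them available. On that reckoning I expect the starting material to be consumed, with product near 93.3 %.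

The forecast agrees in kind: all of the starting material has reacted, product 93.2 % (91.3 % to 94.8 %), though it holds that “the rate barely depends on reagent”.

The flask gives all of the starting material has reacted, with product 94.2 %.

    catalyst intermediate A + product → spent catalyst (k = 0.00468 M⁻¹ min⁻¹)
    starting material + free catalyst ⇌ catalyst intermediate A (K = 4.28 M⁻¹, k = 0.283 M⁻¹ min⁻¹)
    catalyst intermediate B → by-product + catalyst intermediate C (k = 0.417 min⁻¹)
    reagent + catalyst intermediate A → catalyst intermediate B (k = 0.220 M⁻¹ min⁻¹)
    catalyst intermediate C → free catalyst + product (k = 0.0918 min⁻¹)

In this flask, reagent's half-life by its own step is 0.45 d at 0.350 d, far shorter than 15 d, and starting material stands at 0.183 % by 7.50 d. At that product, κ reckons 73.0 % of the catalyst spent, and the flask holds 57.6 %.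

With 0.68 M of starting material in the neighbour, κ spends 20.0 mM, the whole catalyst charge, by 0.400 M of product, or 58.8 %. The neighbour gives 59.0 %, with 100 % of its catalyst spent and 35.1 % of its starting material left.

All runs stem from a simulated flask from invented constants, and the scatter is random.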